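Numbering: oxolane O1, C2 (veratryl), C3 (bearing C6H2OH), C4 (bearing the C7 aroyl group), C5. C2 is a benzylic donor carbon and C4 an acceptor carbon, 1,3-related through C3, and C5 is a lone CH2 between O1 and C4, so the ring is a donor–acceptor cyclopropane (C2–C3–C4) plus formaldehyde (O1, C5).
Retrosynthesis: epimerise C4; cut C7–aryl (aryllithium plus a lactone C7(=O)–O–C6 bridging C4 and C3); add a CO2Me helper on C4; cut O1–C2 and C4–C5 together (formaldehyde); cut C2–C4 and C3–C4 of the cyclopropane (enal plus bromomalonate).
Forward: cyclopropane ring first, lactone ring (the tether) second, oxolane third by (3+2) annulation to a cis-fused furofuranone; then the ester is removed, the aryllithium opens the lactone (C7 ketone and C6 alcohol appear together) and C4 is equilibrated.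
Stereochemistry: C2 and C3 come from the aminocatalyst (trans cyclopropane); C2 is inverted stereospecifically in the annulation, which gives 2,3-cis; C4 is set last under thermodynamic control, trans to C6.
The second acceptor on C4 is a methyl ester and not the C7 ketone: an aroyl group cis to the veratryl donor on the cyclopropane would invite Cloke–Wilson ring expansion under Lewis acid, and a non-enolisable β-keto lactone would be prone to retro-Claisen cleavage on hydrolysis; the lactone carbonyl itself becomes C7.

Key step: step 3

Remark: 1, 2, paraformaldehyde (the source of 6) and 10 are taken as purchased; 13 is drawn as the open-chain ketol although it should be in ring–chain equilibrium with its bicyclic hemiketal.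

Step 1
Reactants: 1 (E)-3,4-dimethoxycinnamaldehyde; 2 dimethyl bromomalonate
Product: 3 dimethyl (2R,3S)-2-formyl-3-(3,4-dimethoxyphenyl)cyclopropane-1,1-dicarboxylate (formyl and aryl trans)
Conditions: (S)-α,α-diphenylprolinol trimethylsilyl ether (20 mol %), 2,6-lutidine (1.1 equiv), CH2Cl2, 0 °C
Reagents that add atoms: none
Why: Aminocatalytic Michael-initiated ring closure (iminium conjugate addition of the bromomalonate, then enamine α-alkylation), in which the silyloxydiphenylmethyl group of the (S)-catalyst blocks one face of the E-iminium ion so that the malonate carbon adds to the open face of the β-carbon (aryl-bearing centre 3S) and the 3-exo-tet closure places the formyl group trans to the aryl group (2R).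

Step 2
Reactants: 3 dimethyl (2R,3S)-2-formyl-3-(3,4-dimethoxyphenyl)cyclopropane-1,1-dicarboxylate
Product: 5 methyl (1S,5R,6S)-6-(3,4-dimethoxyphenyl)-2-oxo-3-oxabicyclo[3.1.0]hexane-1-carboxylate (aryl exo), via hydroxymethyl cyclopropane diester 4 (not isolated)
Conditions: NaBH4 (1.0 equiv), THF/MeOH 4:1, −10 °C → rt
Reagents that add atoms: none
Why: Chemoselective borohydride reduction of the aldehyde followed by intramolecular transesterification, in which only the ester cis to the new CH2O arm can lactonise (5-exo-trig), so the geminal esters are differentiated and C1 becomes a defined stereocentre without any change at the two existing ones.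

Step 3
Reactants: 5 methyl (1S,5R,6S)-6-(3,4-dimethoxyphenyl)-2-oxo-3-oxabicyclo[3.1.0]hexane-1-carboxylate; 6 formaldehyde (charged as paraformaldehyde)
Product: 7 methyl (3aR,4R,6aR)-4-(3,4-dimethoxyphenyl)-1-oxotetrahydro-1H,3H-furo[3,4-c]furan-6a(6H)-carboxylate (cis-fused furofuranone; veratryl endo; ester angular)
Conditions: (CH2O)n (5 equiv), Sn(OTf)2 (10 mol %), 4 Å MS, CH2Cl2, 0 °C → rt
Reagents that add atoms: none
Why: Sn(OTf)2 should chelate the lactone and ester carbonyls of 5 and polarise the C1–C6 bond (the C4–C2 bond in oxolane numbering), the formaldehyde oxygen then attacks the veratryl carbon anti to the breaking bond within a contact ion pair, and the tin-bound malonate-type enolate at C4 closes on the O-methylene oxocarbenium carbon in an aldol (Prins-type) step. The closest known reaction type is the Lewis acid catalysed (3+2) annulation of aldehydes with 2-arylcyclopropane-1,1-diesters, which is stereospecific with inversion at the donor carbon, applied here to formaldehyde and to a diester whose one ester is tied back as the lactone. The one ring that closes is the oxolane, by C4–C5 bond formation in a 5-(enolexo)-endo-trig mode when counted on the C=O+ bond, as in every annulation of this family. C2 is set by inversion of cyclopropane C6, which turns the trans (exo-aryl) cyclopropane into the 2,3-cis oxolane, while C4 is dictated by the lactone tether, since only a cis ring fusion can form, and C3 is carried through unchanged. The step needs cleavage of C1–C6 and not of C1–C5 (secured by the veratryl donor on C6), substitution faster than ionisation at the electron-rich benzylic carbon (secured by the mild divalent tin triflate, low temperature and a short reaction time), and no ring expansion by a neighbouring carbonyl oxygen (secured by the absence of a ketone acceptor).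

Step 4
Reactants: 7 methyl (3aR,4R,6aR)-4-(3,4-dimethoxyphenyl)-1-oxotetrahydro-1H,3H-furo[3,4-c]furan-6a(6H)-carboxylate
Product: 9 (3aR,4R,6aR)-4-(3,4-dimethoxyphenyl)tetrahydro-1H,3H-furo[3,4-c]furan-1-one (cis-fused lactone; veratryl endo), via lithium carboxylate 8 (not isolated)
Conditions: LiCl (3 equiv), H2O (2 equiv), DMSO, 140 °C
Reagents that add atoms: none
Why: Krapcho dealkoxycarbonylation, in which chloride dealkylates the methyl ester by SN2 at CH3 (far faster than at the β-branched lactone CH2), the malonate-type carboxylate loses CO2 and the lactone enolate is protonated to the only possible cis-fused lactone, while the neutral medium leaves the benzylic ether at C2 untouched.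

Step 5
Reactants: 9 (3aR,4R,6aR)-4-(3,4-dimethoxyphenyl)tetrahydro-1H,3H-furo[3,4-c]furan-1-one; 10 5-bromo-1,2,3-trimethoxybenzene
Product: 13 [(2R,3R,4R)-2-(3,4-dimethoxyphenyl)-3-(hydroxymethyl)oxolan-4-yl](3,4,5-trimethoxyphenyl)methanone (all-cis ketol), via 3,4,5-trimethoxyphenyllithium 11 (not isolated), via lithium hemiketalate 12 (not isolated)
Conditions: 10 (1.2 equiv), n-BuLi (1.2 equiv), THF, −78 °C; then 9, THF, −78 °C; AcOH, −78 °C → rt
Reagents that add atoms: none
Why: Bromine–lithium exchange followed by mono-addition of the aryllithium to the γ-lactone from its open convex face, where the tetrahedral lithium hemiketalate should not collapse at −78 °C (so a second addition is held back) and the acidic cold quench releases the C7 ketone and the C6 alcohol together with C4 still cis.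

Step 6
Reactants: 13 [(2R,3R,4R)-2-(3,4-dimethoxyphenyl)-3-(hydroxymethyl)oxolan-4-yl](3,4,5-trimethoxyphenyl)methanone
Product: 14 [(2R,3R,4S)-2-(3,4-dimethoxyphenyl)-3-(hydroxymethyl)oxolan-4-yl](3,4,5-trimethoxyphenyl)methanone (target; 2,3-cis and 3,4-trans)
Conditions: DBU (0.3 equiv), THF, rt
Reagents that add atoms: none
Why: Base-mediated epimerisation through the aryl ketone enolate under thermodynamic control, in which C4 is the only acidic centre, the 3,4-trans isomer relieves the all-cis congestion and cannot close to a hemiketal, and β-elimination of O1 from the enolate is stereoelectronically disfavoured as the reverse of a 5-endo-trig closure.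

Compound list
1 | (E)-3,4-dimethoxycinnamaldehyde | COc1ccc(/C=C/C=O)cc1OC | starting material
2 | dimethyl bromomalonate | COC(=O)C(Br)C(=O)OC | starting material
3 | dimethyl (2R,3S)-2-formyl-3-(3,4-dimethoxyphenyl)cyclopropane-1,1-dicarboxylate | COc1ccc([C@@H]2[C@@H](C=O)C2(C(=O)OC)C(=O)OC)cc1OC | intermediate
4 | dimethyl (2R,3S)-2-(hydroxymethyl)-3-(3,4-dimethoxyphenyl)cyclopropane-1,1-dicarboxylate (formed in the flask) | COc1ccc([C@@H]2[C@@H](CO)C2(C(=O)OC)C(=O)OC)cc1OC | intermediate
5 | methyl (1S,5R,6S)-6-(3,4-dimethoxyphenyl)-2-oxo-3-oxabicyclo[3.1.0]hexane-1-carboxylate | COc1ccc([C@@H]2[C@H]3COC(=O)[C@@]23C(=O)OC)cc1OC | intermediate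
6 | formaldehyde (used as paraformaldehyde) | C=O | starting material
7 | methyl (3aR,4R,6aR)-4-(3,4-dimethoxyphenyl)-1-oxotetrahydro-1H,3H-furo[3,4-c]furan-6a(6H)-carboxylate | COc1ccc([C@@H]2OC[C@]3(C(=O)OC)C(=O)OC[C@H]23)cc1OC | intermediate
8 | lithium (3aR,4R,6aR)-4-(3,4-dimethoxyphenyl)-1-oxotetrahydro-1H,3H-furo[3,4-c]furan-6a(6H)-carboxylate (formed in the flask) | COc1ccc([C@@H]2OC[C@]3(C(=O)[O-])C(=O)OC[C@H]23)cc1OC.[Li+] | intermediate
9 | (3aR,4R,6aR)-4-(3,4-dimethoxyphenyl)tetrahydro-1H,3H-furo[3,4-c]furan-1-one | COc1ccc([C@@H]2OC[C@@H]3C(=O)OC[C@H]23)cc1OC | intermediate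
10 | 5-bromo-1,2,3-trimethoxybenzene | COc1cc(Br)cc(OC)c1OC | starting material
11 | 3,4,5-trimethoxyphenyllithium (formed in the flask) | [Li]c1cc(OC)c(OC)c(OC)c1 | intermediate
12 | lithium hemiketalate of 9 with the aryl group on C7, C7 epimers (formed in the flask) | COc1ccc([C@@H]2OC[C@@H]3C([O-])(c4cc(OC)c(OC)c(OC)c4)OC[C@H]23)cc1OC.[Li+] | intermediate
13 | [(2R,3R,4R)-2-(3,4-dimethoxyphenyl)-3-(hydroxymethyl)oxolan-4-yl](3,4,5-trimethoxyphenyl)methanone | COc1ccc([C@@H]2OC[C@H](C(=O)c3cc(OC)c(OC)c(OC)c3)[C@@H]2CO)cc1OC | intermediate
14 | [(2R,3R,4S)-2-(3,4-dimethoxyphenyl)-3-(hydroxymethyl)oxolan-4-yl](3,4,5-trimethoxyphenyl)methanone | COc1ccc([C@@H]2OC[C@@H](C(=O)c3cc(OC)c(OC)c(OC)c3)[C@@H]2CO)cc1OC | target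

Total step count: 6. Longest linear sequence: 6 steps (1 to 14); 2, 6 and 10 enter as purchased materials without steps of their own.

Steps most likely to fail

Step 3. Formaldehyde is a weak and self-condensing nucleophile, so opening of the activated cyclopropane may lag behind ionisation at the veratryl carbon (loss of the C2 configuration) or behind hydroxymethylation of the electron-rich veratryl ring. The fallback sets out from 5 and runs the same annulation with (E)-cinnamaldehyde, a strongly nucleophilic and well-behaved aldehyde partner (Sn(OTf)2, CH2Cl2, 0 °C), which should give the C5-styryl furofuranone ester F1. The alkene is then cleaved (O3, CH2Cl2/MeOH, −78 °C, then Me2S) to the C5-formyl furofuranone ester F2, and the formyl group is removed by Tsuji–Wilkinson decarbonylation (RhCl(PPh3)3, PhCN, 130 °C; no β-hydrogen is available on the quaternary C4). The C5 configuration is immaterial, and the sequence comes back to the route at 7.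

Step 5. The hemiketalate may collapse during the addition and take up a second aryl group, or the aryllithium may enolise the lactone instead of adding. The fallback sets out from 9 and changes the oxidation level: reduction with i-Bu2AlH (CH2Cl2, −78 °C) should give the lactol F3. Addition of 3,4,5-trimethoxyphenylmagnesium bromide (from 10 and Mg, 3 equiv, THF, 0 °C) to its open hydroxy aldehyde form gives the diol F4, which cannot over-add. Activated MnO2 (CH2Cl2, rt) then oxidises only the benzylic carbinol, and the sequence comes back to the route at 13; any C4 epimer formed on the way is 14 and passes through step 6 unchanged.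

Step 6. The all-cis ketol may be held as its bicyclic hemiketal so firmly that enolisation is slow, or prolonged exposure to base may open the oxolane by β-elimination. The fallback sets out from 13 and removes the ring–chain equilibrium: the open form is trapped through its primary alcohol as the cis silyl ether F5 (TBSCl, imidazole, DMF, rt). Epimerisation with DBU (THF, rt) should then give the trans silyl ether F6, and cleavage with TBAF/AcOH (THF, 0 °C) arrives at 14.

Further compounds
F1 | step 3 | methyl (3aR,4R,6aR)-4-(3,4-dimethoxyphenyl)-1-oxo-6-[(E)-2-phenylethenyl]tetrahydro-1H,3H-furo[3,4-c]furan-6a(6H)-carboxylate (C6 epimers) | COc1ccc([C@@H]2OC(/C=C/c4ccccc4)[C@]3(C(=O)OC)C(=O)OC[C@H]23)cc1OC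
F2 | step 3 | methyl (3aR,4R,6aR)-4-(3,4-dimethoxyphenyl)-6-formyl-1-oxotetrahydro-1H,3H-furo[3,4-c]furan-6a(6H)-carboxylate (C6 epimers) | COc1ccc([C@@H]2OC(C=O)[C@]3(C(=O)OC)C(=O)OC[C@H]23)cc1OC
F3 | step 5 | (3aR,4R,6aR)-4-(3,4-dimethoxyphenyl)tetrahydro-1H,3H-furo[3,4-c]furan-1-ol (anomers) | COc1ccc([C@@H]2OC[C@@H]3C(O)OC[C@H]23)cc1OC
F4 | step 5 | [(2R,3R,4R)-2-(3,4-dimethoxyphenyl)-3-(hydroxymethyl)oxolan-4-yl](3,4,5-trimethoxyphenyl)methanol (carbinol epimers) | COc1ccc([C@@H]2OC[C@H](C(O)c3cc(OC)c(OC)c(OC)c3)[C@@H]2CO)cc1OC
F5 | step 6 | [(2R,3R,4R)-3-({[tert-butyl(dimethyl)silyl]oxy}methyl)-2-(3,4-dimethoxyphenyl)oxolan-4-yl](3,4,5-trimethoxyphenyl)methanone | COc1ccc([C@@H]2OC[C@H](C(=O)c3cc(OC)c(OC)c(OC)c3)[C@@H]2CO[Si](C)(C)C(C)(C)C)cc1OC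
F6 | step 6 | [(2R,3R,4S)-3-({[tert-butyl(dimethyl)silyl]oxy}methyl)-2-(3,4-dimethoxyphenyl)oxolan-4-yl](3,4,5-trimethoxyphenyl)methanone | COc1ccc([C@@H]2OC[C@@H](C(=O)c3cc(OC)c(OC)c(OC)c3)[C@@H]2CO[Si](C)(C)C(C)(C)C)cc1OC
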